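**Retrosynthetic overview**

1. Target 19 comes from alcohol 14 by O-angeloylation at C3–O and release of the phenol from its MOM ether. No ring is formed in the route; the benzene ring is bought.
2. Alcohol 14 contains the 1,5-dien-3-ol C1(H2)=C2(Ar)–C3H(OH)–C4H2–C5H=C6(CH3)2. This is cut at C3–C4 by an enantioselective [2,3]-Wittig rearrangement of the achiral bis(allylic) ether 11.
3. That one step forms C3–C4, sets the only stereocentre (C3) and turns a 1,1-dimethylallyl ether into the linear prenyl unit. A prenyl-metal addition to an aldehyde would give the branched (reverse-prenyl) isomer instead.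
4. Ether 11 comes from Negishi coupling of the arylzinc (MOM-directed ortho-lithiation of 4) with 2-bromoallyl ether 8, which is made from 2-methylbut-3-en-2-ol and 2,3-dibromopropene.
5. Arene 4 comes from 2,4-dimethoxy-3-methylbenzaldehyde by Dakin-type oxidation and MOM protection.

Key step: step 5

Assumption: the sense of induction of the ligand-controlled rearrangement in step 5 cannot be predicted with certainty for this ether class; the (S,S)-ligand is written, the configuration of 14 is to be assigned by Mosher ester analysis, and the equally available (R,R)-ligand is to be used if the first run should give the (R)-alcohol.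

**Route**

Step 1
Reactants: 1 2,4-dimethoxy-3-methylbenzaldehyde
Product: 3 2,4-dimethoxy-3-methylphenol, via aryl formate 2 (not isolated)
Conditions: mCPBA, CH2Cl2, 0 °C to rt; then K2CO3 (cat.), MeOH, rt
Reagents that add atoms: mCPBA (3-chloroperoxybenzoic acid), O=C(OO)c1cccc(Cl)c1
Why: Baeyer–Villiger (Dakin-type) oxidation, in which the electron-rich aryl group (ortho- and para-methoxy) migrates in preference to hydrogen to give the aryl formate, which methanolysis should cleave to the phenol.

Step 2
Reactants: 3 2,4-dimethoxy-3-methylphenol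
Product: 4 1,3-dimethoxy-4-(methoxymethoxy)-2-methylbenzene
Conditions: MOMCl, i-Pr2NEt, CH2Cl2, 0 °C to rt
Reagents that add atoms: chloromethyl methyl ether (MOMCl), COCCl
Why: O-alkylation of the phenol gives the methoxymethyl acetal, which protects the phenol against the organolithium steps and serves as the directing group for the ortho-metalation in step 4.

Step 3
Reactants: 5 2-methylbut-3-en-2-ol; 6 2,3-dibromoprop-1-ene
Product: 8 3-[(2-bromoprop-2-en-1-yl)oxy]-3-methylbut-1-ene, via sodium alkoxide 7 (not isolated)
Conditions: NaH, THF, 0 °C; then 6, n-Bu4NI (cat.), rt to 40 °C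
Reagents that add atoms: none
Why: Williamson ether synthesis, in which the tertiary alkoxide should displace the allylic bromide by SN2 while the vinylic bromide stays untouched.

Step 4
Reactants: 4 1,3-dimethoxy-4-(methoxymethoxy)-2-methylbenzene; 8 3-[(2-bromoprop-2-en-1-yl)oxy]-3-methylbut-1-ene
Product: 11 1,3-dimethoxy-4-(methoxymethoxy)-2-methyl-5-{3-[(2-methylbut-3-en-2-yl)oxy]prop-1-en-2-yl}benzene, via aryllithium 9 (not isolated), via arylzinc chloride 10 (not isolated)
Conditions: n-BuLi, TMEDA, THF, 0 °C; ZnCl2, THF, 0 °C to rt; then 8, Pd(PPh3)4 (cat.), 50 °C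
Reagents that add atoms: none
Why: Directed ortho-metalation should occur at the only position ortho to the OMOM group (a stronger director than OMe), and Li-to-Zn transmetalation followed by Negishi coupling at the vinylic C–Br bond should join the aryl carbon to C2 of the allyl unit without touching the two allylic ether bonds.

Step 5
Reactants: 11 1,3-dimethoxy-4-(methoxymethoxy)-2-methyl-5-{3-[(2-methylbut-3-en-2-yl)oxy]prop-1-en-2-yl}benzene
Product: 14 (3S)-2-[3,5-dimethoxy-2-(methoxymethoxy)-4-methylphenyl]-6-methylhepta-1,5-dien-3-ol, via alpha-lithio ether 12 (not isolated), via lithium alkoxide 13 (not isolated)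
Conditions: t-BuLi (1.3 equiv), 2,2-bis[(4S)-4-isopropyl-4,5-dihydrooxazol-2-yl]propane (1.5 equiv), hexane, −78 °C; then H2O
Reagents that add atoms: none
Why: Proposed new method: the ligand-bound tert-butyllithium removes one of the two enantiotopic hydrogens of the only O–CH2 group (allylic and alpha to oxygen; the other ether carbon is quaternary), and the alpha-alkoxyallyllithium 12 undergoes a concerted suprafacial [2,3]-sigmatropic (Wittig) shift through a five-membered envelope transition state in which C3 bonds to the unsubstituted CH2 terminus of the 1,1-dimethylallyl group while the O–CMe2 bond breaks, giving alkoxide 13. The closest known reactions are the tert-butyllithium/bis(oxazoline)-mediated enantioselective [2,3]-Wittig rearrangements of allyl benzyl and allyl propargyl ethers and the racemic [2,3]-Wittig rearrangement of bis(allylic) ethers, including tertiary allyl ethers that deliver trisubstituted alkenes; new here is ligand control over an alpha-oxyallyl anion that carries a 2-aryl group. No ring is closed. The single new stereocentre C3 is controlled by the C2-symmetric bis(oxazoline) on lithium, either in the enantiotopic deprotonation or in the rearrangement of equilibrating diastereomeric lithium complexes, and the new C5=C6 alkene carries two identical methyl groups, so no alkene geometry has to be controlled. The step needs deprotonation to win over addition of the alkyllithium to the aryl-substituted alkene, and the [2,3] shift to win over radical [1,2] and [1,4] shifts; the kinetic acidity of the O–CH2 group, the twisted electron-rich aryl ring, the unhindered CH2 terminus and the low temperature in a hydrocarbon solvent should secure both.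

Step 6
Reactants: 14 (3S)-2-[3,5-dimethoxy-2-(methoxymethoxy)-4-methylphenyl]-6-methylhepta-1,5-dien-3-ol; 15 angelic acid [(2Z)-2-methylbut-2-enoic acid]
Product: 17 (3S)-2-[3,5-dimethoxy-2-(methoxymethoxy)-4-methylphenyl]-6-methylhepta-1,5-dien-3-yl (2Z)-2-methylbut-2-enoate, via mixed anhydride 16 (not isolated)
Conditions: 15, 2,4,6-trichlorobenzoyl chloride, Et3N, toluene, rt; then 14, 80 °C (no DMAP)
Reagents that add atoms: none
Why: Yamaguchi-type mixed-anhydride esterification run without a nucleophilic catalyst, in which the alcohol should attack the angeloyl carbonyl of 16 (the aroyl carbonyl is shielded by two ortho chlorines), the absence of DMAP should avoid the conjugate addition–elimination that isomerizes angelate to tiglate, and the O-acylation leaves the configuration at C3 untouched.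

Step 7
Reactants: 17 (3S)-2-[3,5-dimethoxy-2-(methoxymethoxy)-4-methylphenyl]-6-methylhepta-1,5-dien-3-yl (2Z)-2-methylbut-2-enoate
Product: 19 (3S)-2-(2-hydroxy-3,5-dimethoxy-4-methylphenyl)-6-methylhepta-1,5-dien-3-yl (2Z)-2-methylbut-2-enoate, via aryl trimethylsilyl ether 18 (not isolated)
Conditions: TMSOTf, 2,2'-bipyridyl, CH2Cl2, 0 °C to rt; then H2O
Reagents that add atoms: none
Why: The bipyridyl-buffered silyl triflate should convert the aromatic MOM acetal into the aryl silyl ether (the methoxymethyl group leaving as an N-(methoxymethyl)bipyridinium salt), and water then frees the phenol under non-protic, near-neutral conditions that should not ionize the allylic ester, protonate the aryl-substituted alkene or isomerize the angelate.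

**Compound list**

1 | 2,4-dimethoxy-3-methylbenzaldehyde | COc1ccc(C=O)c(OC)c1C | starting material
2 | 2,4-dimethoxy-3-methylphenyl formate | COc1ccc(OC=O)c(OC)c1C | intermediate (not isolated)
3 | 2,4-dimethoxy-3-methylphenol | COc1ccc(O)c(OC)c1C | intermediate
4 | 1,3-dimethoxy-4-(methoxymethoxy)-2-methylbenzene | COCOc1ccc(OC)c(C)c1OC | intermediate
5 | 2-methylbut-3-en-2-ol | C=CC(C)(C)O | starting material
6 | 2,3-dibromoprop-1-ene | C=C(Br)CBr | starting material
7 | sodium 2-methylbut-3-en-2-olate | C=CC(C)(C)[O-].[Na+] | intermediate (not isolated)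
8 | 3-[(2-bromoprop-2-en-1-yl)oxy]-3-methylbut-1-ene | C=CC(C)(C)OCC(Br)=C | intermediate
9 | [3,5-dimethoxy-2-(methoxymethoxy)-4-methylphenyl]lithium | [Li]c1cc(OC)c(C)c(OC)c1OCOC | intermediate (not isolated)
10 | chlorido[3,5-dimethoxy-2-(methoxymethoxy)-4-methylphenyl]zinc | Cl[Zn]c1cc(OC)c(C)c(OC)c1OCOC | intermediate (not isolated)
11 | 1,3-dimethoxy-4-(methoxymethoxy)-2-methyl-5-{3-[(2-methylbut-3-en-2-yl)oxy]prop-1-en-2-yl}benzene | C=C(COC(C)(C)C=C)c1cc(OC)c(C)c(OC)c1OCOC | intermediate
12 | {2-[3,5-dimethoxy-2-(methoxymethoxy)-4-methylphenyl]-1-[(2-methylbut-3-en-2-yl)oxy]prop-2-en-1-yl}lithium (ligand-bound, configurationally labile at the C–Li carbon) | [Li]C(OC(C)(C)C=C)C(=C)c1cc(OC)c(C)c(OC)c1OCOC | intermediate (not isolated)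
13 | lithium (3S)-2-[3,5-dimethoxy-2-(methoxymethoxy)-4-methylphenyl]-6-methylhepta-1,5-dien-3-olate | C=C(c1cc(OC)c(C)c(OC)c1OCOC)[C@H](CC=C(C)C)[O-].[Li+] | intermediate (not isolated)
14 | (3S)-2-[3,5-dimethoxy-2-(methoxymethoxy)-4-methylphenyl]-6-methylhepta-1,5-dien-3-ol | C=C(c1cc(OC)c(C)c(OC)c1OCOC)[C@H](CC=C(C)C)O | intermediate
15 | angelic acid [(2Z)-2-methylbut-2-enoic acid] | C/C=C(C)\C(=O)O | starting material
16 | (2Z)-2-methylbut-2-enoic 2,4,6-trichlorobenzoic anhydride | C/C=C(C)\C(=O)OC(=O)c1c(Cl)cc(Cl)cc1Cl | intermediate (not isolated)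
17 | (3S)-2-[3,5-dimethoxy-2-(methoxymethoxy)-4-methylphenyl]-6-methylhepta-1,5-dien-3-yl (2Z)-2-methylbut-2-enoate | C=C(c1cc(OC)c(C)c(OC)c1OCOC)[C@H](CC=C(C)C)OC(=O)/C(C)=C\C | intermediate
18 | (3S)-2-{3,5-dimethoxy-4-methyl-2-[(trimethylsilyl)oxy]phenyl}-6-methylhepta-1,5-dien-3-yl (2Z)-2-methylbut-2-enoate | C=C(c1cc(OC)c(C)c(OC)c1O[Si](C)(C)C)[C@H](CC=C(C)C)OC(=O)/C(C)=C\C | intermediate (not isolated)
19 | (3S)-2-(2-hydroxy-3,5-dimethoxy-4-methylphenyl)-6-methylhepta-1,5-dien-3-yl (2Z)-2-methylbut-2-enoate | C=C(c1cc(OC)c(C)c(OC)c1O)[C@H](CC=C(C)C)OC(=O)/C(C)=C\C | target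

**Step count**

Total steps: 7. Longest linear sequence: 6 (steps 1, 2, 4, 5, 6, 7); step 3 is the side branch.

**Steps most likely to fail**

1. Step 5 (Proposed new method). The ligand may discriminate the enantiotopic hydrogens or the faces of the lithiated ether poorly, the alkyllithium may add to the aryl-substituted alkene instead of deprotonating, or radical [1,2]/[1,4] shifts may compete.
Fallback with known chemistry, setting out from 11 and coming back at 14: ether 11 is rearranged without chiral ligand (n-BuLi, THF, −78 °C, the standard [2,3]-Wittig rearrangement of bis(allylic) ethers) to the racemic alcohol rac-2-[3,5-dimethoxy-2-(methoxymethoxy)-4-methylphenyl]-6-methylhepta-1,5-dien-3-ol F1. Oxidation with Dess–Martin periodinane buffered with NaHCO3 (CH2Cl2, 0 °C) should give the enone 2-[3,5-dimethoxy-2-(methoxymethoxy)-4-methylphenyl]-6-methylhepta-1,5-dien-3-one F2. Corey–Bakshi–Shibata reduction with the (R)-methyl oxazaborolidine and catecholborane (toluene, −78 °C) should return 14: the alpha-arylvinyl group acts as the large substituent and the CH2 group as the small one, so the (R)-catalyst is expected to give the (S)-alcohol by analogy with aryl methyl ketones. The stereocentre is then set by reagent-controlled carbonyl reduction and not in the rearrangement.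

2. Step 6. The (Z)-acyl group may isomerize to the (E)-tiglate through reversible conjugate addition of chloride or amine during the heating, or acyl transfer from the mixed anhydride to the hindered secondary alcohol may be slow and incomplete.
Fallback setting out from 14 and coming back at 17: alcohol 14 is esterified (DCC, DMAP, CH2Cl2) with 2-[bis(2,2,2-trifluoroethoxy)phosphoryl]propanoic acid to the phosphonate ester (3S)-2-[3,5-dimethoxy-2-(methoxymethoxy)-4-methylphenyl]-6-methylhepta-1,5-dien-3-yl 2-[bis(2,2,2-trifluoroethoxy)phosphoryl]propanoate F3, a mixture of epimers at the phosphorus-bearing carbon. Still–Gennari olefination (KHMDS, 18-crown-6, THF, −78 °C; acetaldehyde) should then build the (Z)-2-methylbut-2-enoate on the substrate and give 17. The angelate double bond is thus formed Z-selectively in place and not carried through an acyl transfer.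

3. Step 4. Metalation may occur in part at the position ortho to the 4-methoxy group, or the vinylic bromide may be consumed by halogen–metal exchange or elimination instead of cross-coupling.
Fallback setting out from 4 and 5 and coming back at 11: alcohol 5 is O-alkylated (NaH, THF) with 2-chloro-N-methoxy-N-methylacetamide to the Weinreb amide N-methoxy-N-methyl-2-[(2-methylbut-3-en-2-yl)oxy]acetamide F4. Aryllithium 9, made from 4 as in step 4, is added to F4 (THF, −78 °C) to give the ketone 1-[3,5-dimethoxy-2-(methoxymethoxy)-4-methylphenyl]-2-[(2-methylbut-3-en-2-yl)oxy]ethan-1-one F5. Wittig methylenation (Ph3P=CH2, THF, 0 °C to rt) should give 11. The aryl–C2 bond is then made by acyl substitution and the C1=C2 alkene by olefination, with no palladium step and no vinylic halide.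

**Further compounds**

F1 | step 5 | rac-2-[3,5-dimethoxy-2-(methoxymethoxy)-4-methylphenyl]-6-methylhepta-1,5-dien-3-ol | C=C(c1cc(OC)c(C)c(OC)c1OCOC)C(O)CC=C(C)C
F2 | step 5 | 2-[3,5-dimethoxy-2-(methoxymethoxy)-4-methylphenyl]-6-methylhepta-1,5-dien-3-one | C=C(c1cc(OC)c(C)c(OC)c1OCOC)C(=O)CC=C(C)C
F3 | step 6 | (3S)-2-[3,5-dimethoxy-2-(methoxymethoxy)-4-methylphenyl]-6-methylhepta-1,5-dien-3-yl 2-[bis(2,2,2-trifluoroethoxy)phosphoryl]propanoate | C=C(c1cc(OC)c(C)c(OC)c1OCOC)[C@H](CC=C(C)C)OC(=O)C(C)P(=O)(OCC(F)(F)F)OCC(F)(F)F
F4 | step 4 | N-methoxy-N-methyl-2-[(2-methylbut-3-en-2-yl)oxy]acetamide | CON(C)C(=O)COC(C)(C)C=C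
F5 | step 4 | 1-[3,5-dimethoxy-2-(methoxymethoxy)-4-methylphenyl]-2-[(2-methylbut-3-en-2-yl)oxy]ethan-1-one | O=C(COC(C)(C)C=C)c1cc(OC)c(C)c(OC)c1OCOC
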